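**Retrosynthetic overview**

- The strategy rests on the benzenoid ring C4a–C5–C6–C7–C8–C8a, which carries OMe on C5 and OH on C8, unsymmetrical with respect to the side chain on C2. This ring is made last, so the pattern never has to be sorted out on a naphthalene.
- Target 16 comes from the C8 acetate 15 by mild methanolysis of the peri aryl ester.
- 15 is disconnected at C4a–C5 and C8–C8a into the chiral bromobenzoquinone 7 and the diene 12. The ring closes by [4+2] addition, loss of HBr and extrusion of ethylene.
- 7 comes from aldehyde 1 by asymmetric allylboration (sets the S carbinol carbon), cross-metathesis, Steglich esterification and CAN oxidation of the single benzene ring.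
- 12 comes from 1,4-dimethoxybenzene 8 by Birch reduction, hydrolysis of one enol ether and O-acetylation of the dienolate.

Key step: step 8

Remark: the four sp3 ring carbons made in the cycloaddition are transient, so 13 and 14 are carried as diastereomer mixtures and drawn without configuration there; 1 and the pentane solution of (−)-Ipc2B(allyl) are taken as purchased.

**Route**

Step 1
Reactants: 1 4-bromo-2,5-dimethoxybenzaldehyde
Product: 3 (S)-1-(4-bromo-2,5-dimethoxyphenyl)but-3-en-1-ol, via borinate ester 2 (not isolated)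
Conditions: (−)-Ipc2B(allyl) (1 M in pentane), Et2O, −78 °C; then aq. NaOH, H2O2, 0 °C → rt
Reagents that add atoms: (−)-B-allyldiisopinocampheylborane, C=CCB([C@H]1[C@H](C)[C@H]2C[C@@H](C1)C2(C)C)[C@H]1[C@H](C)[C@H]2C[C@@H](C1)C2(C)C
Why: Brown asymmetric allylboration passes through a closed chair transition state in which the isopinocampheyl groups derived from (+)-α-pinene should direct allyl to the Si face of the aryl aldehyde, which sets the (S) carbinol carbon, and alkaline peroxide then cleaves the borinate 2.

Step 2
Reactants: 3 (S)-1-(4-bromo-2,5-dimethoxyphenyl)but-3-en-1-ol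
Product: 4 (S)-1-(4-bromo-2,5-dimethoxyphenyl)-4-methylpent-3-en-1-ol
Conditions: Grubbs II (cat.), 2-methylbut-2-ene (excess), CH2Cl2, 40 °C
Reagents that add atoms: 2-methylbut-2-ene, CC=C(C)C
Why: Olefin cross-metathesis with 2-methylbut-2-ene should exchange the terminal =CH2 for =CMe2 with loss of volatile propene, and the free alcohol, the aryl bromide and the stereocentre are not involved.

Step 3
Reactants: 4 (S)-1-(4-bromo-2,5-dimethoxyphenyl)-4-methylpent-3-en-1-ol; 5 3-methylbut-2-enoic acid
Product: 6 (S)-1-(4-bromo-2,5-dimethoxyphenyl)-4-methylpent-3-en-1-yl 3-methylbut-2-enoate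
Conditions: DCC, DMAP (cat.), CH2Cl2, 0 °C → rt
Reagents that add atoms: none
Why: Steglich esterification acylates the alcohol oxygen without breaking the C–O bond of the stereocentre (retention), and carbodiimide activation avoids the vinylketene route by which the acid chloride with amine base would deconjugate the acyl group.

Step 4
Reactants: 6 (S)-1-(4-bromo-2,5-dimethoxyphenyl)-4-methylpent-3-en-1-yl 3-methylbut-2-enoate
Product: 7 (S)-2-bromo-5-[4-methyl-1-(3-methylbut-2-enoyloxy)pent-3-enyl]-1,4-benzoquinone
Conditions: CAN, MeCN/H2O, 0 °C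
Reagents that add atoms: water, O
Why: CAN oxidative demethylation of a para-dimethoxyarene should give the para-quinone unambiguously because only one benzene ring with one pair of para OMe groups is present, and the bromine, the ester and the trisubstituted alkenes should tolerate the short contact at 0 °C.

Step 5
Reactants: 8 1,4-dimethoxybenzene
Product: 9 1,4-dimethoxycyclohexa-1,4-diene
Conditions: Li, NH3 (l), THF, t-BuOH, −78 → −33 °C
Reagents that add atoms: none
Why: Birch reduction of an alkoxyarene protonates the unsubstituted positions, so both methoxy groups should remain on the two isolated double bonds of the 1,4-diene.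

Step 6
Reactants: 9 1,4-dimethoxycyclohexa-1,4-diene
Product: 10 4-methoxycyclohex-3-en-1-one
Conditions: (CO2H)2 (cat.), H2O (1 equiv), THF, 0 °C
Reagents that add atoms: water, O
Why: Acid-catalysed enol ether hydrolysis should stop after one site because water is limiting and the remaining enol ether is made less basic by the new carbonyl, and the weak acid should leave the β,γ-double bond in place.

Step 7
Reactants: 10 4-methoxycyclohex-3-en-1-one
Product: 12 4-methoxycyclohexa-1,3-dien-1-yl acetate (4-acetoxy-1-methoxycyclohexa-1,3-diene), via potassium dienolate 11 (not isolated)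
Conditions: KHMDS, THF, −78 °C; Ac2O, −78 → 0 °C
Reagents that add atoms: acetic anhydride, CC(=O)OC(C)=O
Why: Deprotonation at C2, which is both α to the carbonyl and allylic to the enol ether, should give the conjugated dienolate 11, and the hard anhydride should acylate the potassium enolate on oxygen (enol acetate formation from a preformed enolate).

Step 8
Reactants: 7 (S)-2-bromo-5-[4-methyl-1-(3-methylbut-2-enoyloxy)pent-3-enyl]-1,4-benzoquinone; 12 4-methoxycyclohexa-1,3-dien-1-yl acetate
Product: 15 (S)-8-acetoxy-5-methoxy-2-[4-methyl-1-(3-methylbut-2-enoyloxy)pent-3-enyl]-1,4-naphthoquinone, via bromo cycloadduct 13 (not isolated), via ethano-bridged quinone 14 (not isolated)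
Conditions: 12 (1.5 equiv), PhMe, 0 °C → rt; Et3N (1.1 equiv), 0 °C; filter; PhMe, 110 °C
Reagents that add atoms: none
Why: The electron-rich diene 12 should add in a normal-demand suprafacial [4+2] cycloaddition to the bromo-substituted C=C of 7, the more electron-poor of the two quinone double bonds, forming the future C8–C8a and C4a–C5 bonds in the bicyclo[2.2.2]octene adduct 13; the closest known reaction is the halogen-directed quinone Diels–Alder reaction of 1-alkoxycyclohexa-1,3-dienes. Et3N then removes the ring-fusion hydrogen α to the carbonyl and bromide leaves from the β-carbon (E1cB), which restores the ene-dione in 14. On heating, 14 should undergo a retro-Diels–Alder (Alder–Rickert) reaction that expels the CH2–CH2 bridge as ethylene and leaves the new six-membered carbocycle aromatic; both oxygens sit on bridgeheads, cannot be eliminated, and end up as C5–OMe and C8–OAc. The one new ring is therefore closed by intermolecular [4+2] annulation onto the quinone followed by aromatisation, not by a cyclisation. No stereocentre is created in the product, since the sp3 carbons of 13 and 14 become planar, and the (S) carbinol carbon is a spectator under the short, mild base treatment. The step needs site and regioselectivity: bromine makes its own double bond the dienophile and sends the more nucleophilic diene terminus to the halogen-free carbon, and because OMe is a much stronger donor than OAc that terminus is the acetoxy-bearing carbon, so OAc should arrive peri to the C1 carbonyl next to the side chain and OMe peri to C4.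

Step 9
Reactants: 15 (S)-8-acetoxy-5-methoxy-2-[4-methyl-1-(3-methylbut-2-enoyloxy)pent-3-enyl]-1,4-naphthoquinone
Product: 16 (S)-8-hydroxy-5-methoxy-2-[4-methyl-1-(3-methylbut-2-enoyloxy)pent-3-enyl]-1,4-naphthoquinone
Conditions: K2CO3 (cat.), MeOH/THF, 0 °C; then AcOH
Reagents that add atoms: none
Why: Base-catalysed transesterification should cleave the peri aryl acetate, an activated ester whose leaving phenoxide is stabilised by the quinone carbonyl, far faster than the secondary β,β-dimethylacrylate, whose carbonyl is deactivated by conjugation and shielded.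

**Compound list**

1 | 4-bromo-2,5-dimethoxybenzaldehyde | COc1cc(Br)c(OC)cc1C=O | starting material
2 | (S)-1-(4-bromo-2,5-dimethoxyphenyl)but-3-en-1-yl diisopinocampheylborinate (Ipc from (+)-α-pinene) | COc1cc(Br)c(OC)cc1[C@H](CC=C)OB([C@H]1[C@H](C)[C@H]2C[C@@H](C1)C2(C)C)[C@H]1[C@H](C)[C@H]2C[C@@H](C1)C2(C)C | intermediate
3 | (S)-1-(4-bromo-2,5-dimethoxyphenyl)but-3-en-1-ol | COc1cc(Br)c(OC)cc1[C@H](CC=C)O | intermediate
4 | (S)-1-(4-bromo-2,5-dimethoxyphenyl)-4-methylpent-3-en-1-ol | COc1cc(Br)c(OC)cc1[C@H](CC=C(C)C)O | intermediate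
5 | 3-methylbut-2-enoic acid | CC(C)=CC(=O)O | starting material
6 | (S)-1-(4-bromo-2,5-dimethoxyphenyl)-4-methylpent-3-en-1-yl 3-methylbut-2-enoate | COc1cc(Br)c(OC)cc1[C@H](CC=C(C)C)OC(=O)C=C(C)C | intermediate
7 | (S)-2-bromo-5-[4-methyl-1-(3-methylbut-2-enoyloxy)pent-3-enyl]-1,4-benzoquinone | O=C1C=C(Br)C(=O)C=C1[C@H](CC=C(C)C)OC(=O)C=C(C)C | intermediate
8 | 1,4-dimethoxybenzene | COc1ccc(OC)cc1 | starting material
9 | 1,4-dimethoxycyclohexa-1,4-diene | COC1=CCC(OC)=CC1 | intermediate
10 | 4-methoxycyclohex-3-en-1-one | COC1=CCC(=O)CC1 | intermediate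
11 | potassium 4-methoxycyclohexa-1,3-dien-1-olate | COC1=CC=C([O-])CC1.[K+] | intermediate
12 | 4-methoxycyclohexa-1,3-dien-1-yl acetate (4-acetoxy-1-methoxycyclohexa-1,3-diene) | COC1=CC=C(OC(C)=O)CC1 | intermediate
13 | 1-acetoxy-4a-bromo-4-methoxy-7-[(S)-4-methyl-1-(3-methylbut-2-enoyloxy)pent-3-enyl]-1,4,4a,8a-tetrahydro-1,4-ethanonaphthalene-5,8-dione (diastereomer mixture at C1, C4, C4a, C8a) | O=C1C([C@H](CC=C(C)C)OC(=O)C=C(C)C)=CC(=O)C2(Br)C1C1(OC(C)=O)C=CC2(OC)CC1 | intermediate
14 | 1-acetoxy-4-methoxy-7-[(S)-4-methyl-1-(3-methylbut-2-enoyloxy)pent-3-enyl]-1,4-dihydro-1,4-ethanonaphthalene-5,8-dione (diastereomer mixture at the bridgeheads) | O=C1C([C@H](CC=C(C)C)OC(=O)C=C(C)C)=CC(=O)C2=C1C1(OC(C)=O)C=CC2(OC)CC1 | intermediate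
15 | (S)-8-acetoxy-5-methoxy-2-[4-methyl-1-(3-methylbut-2-enoyloxy)pent-3-enyl]-1,4-naphthoquinone | COc1ccc(OC(C)=O)c2c1C(=O)C=C([C@H](CC=C(C)C)OC(=O)C=C(C)C)C2=O | intermediate
16 | (S)-8-hydroxy-5-methoxy-2-[4-methyl-1-(3-methylbut-2-enoyloxy)pent-3-enyl]-1,4-naphthoquinone | COc1ccc(O)c2c1C(=O)C=C([C@H](CC=C(C)C)OC(=O)C=C(C)C)C2=O | target

**Step count**

Total: 9 steps. Longest linear sequence: 6 steps (1 → 3 → 4 → 6 → 7 → 15 → 16); the diene branch (8 → 9 → 10 → 12) has 3 steps and joins at step 8.

**Steps most likely to fail**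

1. Step 8. Under amine and at 110 °C the acyloxy-bearing carbon next to the quinone may tautomerise towards a quinone methide, which would erode its configuration or expel the carboxylate before ethylene has left. The fallback sets out from 4 and returns at 15; it carries the carbinol as a silyl ether through the cascade and installs the ester afterwards. The alcohol 4 is silylated (TBSCl, imidazole, DMF) to (S)-[1-(4-bromo-2,5-dimethoxyphenyl)-4-methylpent-3-enyloxy](tert-butyl)dimethylsilane F1. CAN (MeCN/H2O, 0 °C, short contact) should oxidise this to (S)-2-bromo-5-[1-(tert-butyldimethylsilyloxy)-4-methylpent-3-enyl]-1,4-benzoquinone F2. With 12 under the conditions of step 8 this should pass through the silyloxy bromo cycloadduct F3 and the silyloxy ethano-bridged quinone F4 to (S)-8-acetoxy-2-[1-(tert-butyldimethylsilyloxy)-4-methylpent-3-enyl]-5-methoxy-1,4-naphthoquinone F5. HF·pyridine (THF, 0 °C) should then free (S)-8-acetoxy-2-(1-hydroxy-4-methylpent-3-enyl)-5-methoxy-1,4-naphthoquinone F6 with the aryl acetate intact, and Steglich esterification with 5 (DCC, DMAP) should give 15.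

2. Step 7. Deprotonation may occur on the C6 side, the dienolate may be acylated on carbon, or the acid-labile diene may be lost on isolation. The fallback sets out from 10 and returns at 12; it makes enolisation degenerate and forms the enol ether last. Methanol is added across the enol ether (MeOH 1.1 equiv, cat. PPTS, CH2Cl2, 0 °C) to give 4,4-dimethoxycyclohexan-1-one F7, a ketone with two equivalent α-positions. LDA (THF, −78 °C) should give lithium 4,4-dimethoxycyclohex-1-en-1-olate F8, and acetic anhydride should trap it as 4,4-dimethoxycyclohex-1-en-1-yl acetate F9. TMSOTf with i-Pr2NEt (CH2Cl2, −20 °C) should then eliminate methanol from the ketal towards the allylic CH2, which gives the conjugated diene 12.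

3. Step 9. Discrimination between the two esters may be insufficient, so that the senecioate is cleaved along with the aryl acetate. The fallback sets out from 15 and returns at 16; it moves the selectivity from ester cleavage to ester formation. Both esters are cleaved (aq. NaOH, MeOH, 0 °C, argon; then dilute acid) to (S)-8-hydroxy-2-(1-hydroxy-4-methylpent-3-enyl)-5-methoxy-1,4-naphthoquinone F10. The side-chain alcohol alone should then be acylated with 5 (DCC, DMAP, CH2Cl2, 0 °C), because the C8 hydroxyl is held in a hydrogen bond to the C1 carbonyl and is a poor nucleophile; this gives 16.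

**Further compounds**

F1 | step 8 | (S)-[1-(4-bromo-2,5-dimethoxyphenyl)-4-methylpent-3-enyloxy](tert-butyl)dimethylsilane | COc1cc(Br)c(OC)cc1[C@H](CC=C(C)C)O[Si](C)(C)C(C)(C)C
F2 | step 8 | (S)-2-bromo-5-[1-(tert-butyldimethylsilyloxy)-4-methylpent-3-enyl]-1,4-benzoquinone | O=C1C=C(Br)C(=O)C=C1[C@H](CC=C(C)C)O[Si](C)(C)C(C)(C)C
F3 | step 8 | silyloxy bromo cycloadduct: 1-acetoxy-4a-bromo-7-[(S)-1-(tert-butyldimethylsilyloxy)-4-methylpent-3-enyl]-4-methoxy-1,4,4a,8a-tetrahydro-1,4-ethanonaphthalene-5,8-dione (diastereomer mixture) | O=C1C([C@H](CC=C(C)C)O[Si](C)(C)C(C)(C)C)=CC(=O)C2(Br)C1C1(OC(C)=O)C=CC2(OC)CC1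
F4 | step 8 | silyloxy ethano-bridged quinone: 1-acetoxy-7-[(S)-1-(tert-butyldimethylsilyloxy)-4-methylpent-3-enyl]-4-methoxy-1,4-dihydro-1,4-ethanonaphthalene-5,8-dione (diastereomer mixture) | O=C1C([C@H](CC=C(C)C)O[Si](C)(C)C(C)(C)C)=CC(=O)C2=C1C1(OC(C)=O)C=CC2(OC)CC1
F5 | step 8 | (S)-8-acetoxy-2-[1-(tert-butyldimethylsilyloxy)-4-methylpent-3-enyl]-5-methoxy-1,4-naphthoquinone | COc1ccc(OC(C)=O)c2c1C(=O)C=C([C@H](CC=C(C)C)O[Si](C)(C)C(C)(C)C)C2=O
F6 | step 8 | (S)-8-acetoxy-2-(1-hydroxy-4-methylpent-3-enyl)-5-methoxy-1,4-naphthoquinone | COc1ccc(OC(C)=O)c2c1C(=O)C=C([C@H](CC=C(C)C)O)C2=O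
F7 | step 7 | 4,4-dimethoxycyclohexan-1-one | COC1(OC)CCC(=O)CC1
F8 | step 7 | lithium 4,4-dimethoxycyclohex-1-en-1-olate | COC1(OC)CC=C([O-])CC1.[Li+]
F9 | step 7 | 4,4-dimethoxycyclohex-1-en-1-yl acetate | COC1(OC)CC=C(OC(C)=O)CC1
F10 | step 9 | (S)-8-hydroxy-2-(1-hydroxy-4-methylpent-3-enyl)-5-methoxy-1,4-naphthoquinone | COc1ccc(O)c2c1C(=O)C=C([C@H](CC=C(C)C)O)C2=O
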